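**Retrosynthetic overview**

1. Target 38 comes from cyclodec-1(10)-ene-3,8-dione 25: the 8,12-lactone by reduction of the C8 ketone, C4=C15 by β-loss of pivalate from C15, then C13, the angelate and the 1,10-oxirane.
2. The strategy rests on this feature: C3 and C8 are both at carbonyl level and lie 1,6 across the ten-membered ring with the Z C1=C10 olefin between them, so C3–C2–C1=C10–C9–C8 is the 1,4-diene ring of a Birch-reduced 6-methyltetralin. Ozone cuts the C3=C8 ring-fusion olefin of hexahydronaphthalene 23 and unveils the ten-membered ring.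
3. 23 comes from Birch reduction of tetralin lactone 14, whose six-membered ring B already carries C4, C5, C6 and C7.
4. 14 comes from cis-1,4-dihydronaphthalene acid 12 (anti epoxidation and lactonisation set C5 and C6), 12 from an Ireland–Claisen rearrangement (C7), and that from Sharpless epoxidation and benzylic hydrogenolysis of an allylic alcohol made from 6-methyl-1-tetralone 1.
5. Ring order: rings A and B come with 1; a temporary 6,12-γ-lactone (step 9); the ten-membered ring (step 16); the 8,12-γ-lactone (step 17); the oxirane (step 23).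

Key step: step 16

Remark: germacrane numbering (C1–C15) is used for all intermediates, and β is the face of the C7 side chain. The C4 stereocentre is a spectator that is erased in step 19. The C3 carbinol of 26–30 is left as an epimer mixture because it is reoxidised.

**Route**

Step 1
Reactants: 1 6-methyl-1-tetralone
Product: 2 6-methyl-3,4-dihydronaphthalen-1-yl trifluoromethanesulfonate
Conditions: Tf2O, 2,6-di-tert-butyl-4-methylpyridine, CH2Cl2, 0 °C → rt
Reagents that add atoms: trifluoromethanesulfonic anhydride, O=S(=O)(OS(=O)(=O)C(F)(F)F)C(F)(F)F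
Why: Enol triflate formation is standard for 1-tetralones (only one enolisable side) and fixes the C4=C5 olefin at which C15 is attached.

Step 2
Reactants: 2 6-methyl-3,4-dihydronaphthalen-1-yl trifluoromethanesulfonate
Product: 3 (6-methyl-3,4-dihydronaphthalen-1-yl)methanol
Conditions: Bu3SnCH2OH, Pd(PPh3)4 (5 mol %), LiCl, 1,4-dioxane, 100 °C
Reagents that add atoms: (tributylstannyl)methanol, OC[Sn](CCCC)(CCCC)CCCC
Why: Stille coupling of an alkenyl triflate, in which the α-oxygenated CH2OH group transfers from tin in preference to butyl, should give the trisubstituted allylic alcohol (C15 in place) directly.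

Step 3
Reactants: 3 (6-methyl-3,4-dihydronaphthalen-1-yl)methanol
Product: 4 [(1S,2S)-1,2-epoxy-6-methyl-1,2,3,4-tetrahydronaphthalen-1-yl]methanol
Conditions: Ti(OiPr)4 (10 mol %), L-(+)-diethyl tartrate (12 mol %), t-BuOOH, 4 Å molecular sieves, CH2Cl2, −20 °C
Reagents that add atoms: tert-butyl hydroperoxide, CC(C)(C)OO
Why: Sharpless asymmetric epoxidation of a trisubstituted allylic alcohol, where the L-(+)-tartrate complex should deliver oxygen to the face that gives the (S,S)-epoxide (same sense as for (E)-2-alken-1-ols and 1-cyclohexenylmethanol), setting C4 and C5 and the absolute configuration from which all later centres are relayed.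

Step 4
Reactants: 4 [(1S,2S)-1,2-epoxy-6-methyl-1,2,3,4-tetrahydronaphthalen-1-yl]methanol
Product: 5 (1S,2S)-1-(hydroxymethyl)-6-methyl-1,2,3,4-tetrahydronaphthalen-2-ol (cis)
Conditions: H2 (1 atm), Pd/C, EtOAc, rt
Reagents that add atoms: none
Why: Hydrogenolysis of an aryl epoxide on palladium should cleave only the benzylic C4–O bond with inversion, so hydrogen enters anti to oxygen and the C4 CH2OH and the retained C5 hydroxyl end up cis.

Step 5
Reactants: 5 (1S,2S)-1-(hydroxymethyl)-6-methyl-1,2,3,4-tetrahydronaphthalen-2-ol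
Product: 7 [(1S,2S)-2-acetoxy-6-methyl-1,2,3,4-tetrahydronaphthalen-1-yl]methyl pivalate, via mono-pivalate 6 (not isolated)
Conditions: t-BuCOCl (1.05 equiv), pyridine, CH2Cl2, −20 °C; then Ac2O, DMAP (cat.), rt
Reagents that add atoms: pivaloyl chloride, CC(C)(C)C(Cl)=O; acetic anhydride, CC(=O)OC(C)=O
Why: Acylation with the hindered acid chloride should discriminate the primary from the secondary hydroxyl, and acetylation of the remaining C5 hydroxyl supplies the ester for the Claisen step.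

Step 6
Reactants: 7 [(1S,2S)-2-acetoxy-6-methyl-1,2,3,4-tetrahydronaphthalen-1-yl]methyl pivalate
Product: 8 [(1S,2S)-2-acetoxy-4-bromo-6-methyl-1,2,3,4-tetrahydronaphthalen-1-yl]methyl pivalate (epimers at the bromide carbon, used crude)
Conditions: NBS (1.05 equiv), AIBN (cat.), PhCF3, 80 °C
Reagents that add atoms: N-bromosuccinimide, O=C1CCC(=O)N1Br
Why: Wohl–Ziegler bromination should occur at C7, the only benzylic CH2, because the tertiary C4–H lies near the arene plane (side chain pseudoaxial) and is deactivated by two β-acyloxy groups, and the aryl methyl is a slower primary site.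

Step 7
Reactants: 8 [(1S,2S)-2-acetoxy-4-bromo-6-methyl-1,2,3,4-tetrahydronaphthalen-1-yl]methyl pivalate
Product: 9 [(1S,2S)-2-acetoxy-6-methyl-1,2-dihydronaphthalen-1-yl]methyl pivalate
Conditions: DBU, THF, 0 °C → rt
Reagents that add atoms: none
Why: E2 dehydrobromination of the secondary benzylic bromide gives the styrenic C6=C7 olefin, and since bromide is a far better leaving group than the allylic acetate, loss of acetic acid (aromatisation) should not compete at this temperature.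

Step 8
Reactants: 9 [(1S,2S)-2-acetoxy-6-methyl-1,2-dihydronaphthalen-1-yl]methyl pivalate
Product: 12 2-[(1R,4S)-7-methyl-4-(pivaloyloxymethyl)-1,4-dihydronaphthalen-1-yl]acetic acid (cis-1,4), via silyl ketene acetal 10 (not isolated), via trimethylsilyl ester 11 (not isolated)
Conditions: LiN(iPr)2 (LDA), Me3SiCl/Et3N, THF, −78 °C → 50 °C; then 1 M HCl, 0 °C
Reagents that add atoms: none
Why: Ireland–Claisen rearrangement, a suprafacial [3,3] shift across C5–C6=C7, should form the C7–C11 bond on the face that carried the C5 oxygen, i.e. cis to the C4 side chain, and move the olefin to C5=C6.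

Step 9
Reactants: 12 2-[(1R,4S)-7-methyl-4-(pivaloyloxymethyl)-1,4-dihydronaphthalen-1-yl]acetic acid
Product: 14 [(3aS,4S,5S,9bS)-4-hydroxy-8-methyl-2-oxo-1,2,3a,4,5,9b-hexahydronaphtho[2,1-b]furan-5-yl]methyl pivalate (cis-fused γ-lactone), via epoxy acid 13 (not isolated)
Conditions: mCPBA, CH2Cl2, 0 °C → rt; then camphorsulfonic acid (cat.)
Reagents that add atoms: 3-chloroperoxybenzoic acid, O=C(OO)c1cccc(Cl)c1
Why: Prilezhaev epoxidation should occur on the face opposite the two cis pseudoaxial side chains, and the acid then opens the epoxide at C6 from the rear (5-exo, inversion), which sets the C6 oxygen cis to the C7 chain and the C5 hydroxyl trans to it; a syn epoxide could not lactonise.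

Step 10
Reactants: 14 [(3aS,4S,5S,9bS)-4-hydroxy-8-methyl-2-oxo-1,2,3a,4,5,9b-hexahydronaphtho[2,1-b]furan-5-yl]methyl pivalate
Product: 15 lithium 2-[(1S,2S,3S,4S)-2,3-dihydroxy-4-(hydroxymethyl)-7-methyl-1,2,3,4-tetrahydronaphthalen-1-yl]acetate (crude salt after evaporation)
Conditions: LiOH·H2O (3 equiv), THF/MeOH/H2O, 40 °C; evaporate, dry
Reagents that add atoms: lithium hydroxide, [Li+].[OH-]
Why: Saponification opens the lactone to a carboxylate that is inert to dissolving metal and removes the pivalate, so the Birch substrate carries no reducible ester and no silyl group.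

Step 11
Reactants: 15 lithium 2-[(1S,2S,3S,4S)-2,3-dihydroxy-4-(hydroxymethyl)-7-methyl-1,2,3,4-tetrahydronaphthalen-1-yl]acetate
Product: 17 (3aS,4S,5S,9bS)-4-hydroxy-5-(hydroxymethyl)-8-methyl-3a,4,5,6,9,9b-hexahydronaphtho[2,1-b]furan-2(1H)-one, via dienyl hydroxy acid 16 (not isolated)
Conditions: Li, NH3 (l), THF, t-BuOH, −78 → −33 °C; NH4Cl; then 1 M HCl to pH 3, 0 °C → rt
Reagents that add atoms: none
Why: Birch reduction of the 1,2,4-trialkylbenzene should protonate the two unsubstituted para-related carbons C2 and C9, leaving the C3=C8 tetrasubstituted and C1=C10 trisubstituted olefins (no benzylic heteroatom, alkoxides and carboxylate inert), and acidification recloses the cis γ-lactone, which distinguishes the C6 from the C5 hydroxyl.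

Step 12
Reactants: 17 (3aS,4S,5S,9bS)-4-hydroxy-5-(hydroxymethyl)-8-methyl-3a,4,5,6,9,9b-hexahydronaphtho[2,1-b]furan-2(1H)-one
Product: 18 [(3aS,4S,5S,9bS)-4-hydroxy-8-methyl-2-oxo-1,2,3a,4,5,6,9,9b-octahydronaphtho[2,1-b]furan-5-yl]methyl pivalate
Conditions: t-BuCOCl, pyridine, CH2Cl2, −20 → 0 °C
Reagents that add atoms: pivaloyl chloride, CC(C)(C)C(Cl)=O
Why: Selective acylation of the primary C15 hydroxyl over the hindered secondary C5 hydroxyl installs the later leaving group.

Step 13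
Reactants: 18 [(3aS,4S,5S,9bS)-4-hydroxy-8-methyl-2-oxo-1,2,3a,4,5,6,9,9b-octahydronaphtho[2,1-b]furan-5-yl]methyl pivalate
Product: 19 [(3aS,4S,5S,9bS)-8-methyl-2-oxo-4-(triethylsilyloxy)-1,2,3a,4,5,6,9,9b-octahydronaphtho[2,1-b]furan-5-yl]methyl pivalate
Conditions: Et3SiCl, imidazole, DMF, 0 °C
Reagents that add atoms: chlorotriethylsilane, CC[Si](Cl)(CC)CC
Why: Silylation of the only free hydroxyl places the more labile silyl group on C5, where the angelate will go.

Step 14
Reactants: 19 [(3aS,4S,5S,9bS)-8-methyl-2-oxo-4-(triethylsilyloxy)-1,2,3a,4,5,6,9,9b-octahydronaphtho[2,1-b]furan-5-yl]methyl pivalate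
Product: 22 2-[(1S,2S,3S,4S)-2-(tert-butyldimethylsilyloxy)-7-methyl-4-(pivaloyloxymethyl)-3-(triethylsilyloxy)-1,2,3,4,5,8-hexahydronaphthalen-1-yl]acetic acid, via lithium hydroxy carboxylate 20 (not isolated), via silyl ether silyl ester 21 (not isolated)
Conditions: LiOH (1.2 equiv), THF/H2O, 0 °C; evaporate; t-BuMe2SiOTf, 2,6-lutidine, CH2Cl2, −78 → 0 °C; then K2CO3, MeOH/H2O, 0 °C; pH 5 buffer
Reagents that add atoms: lithium hydroxide, [Li+].[OH-]; tert-butyldimethylsilyl trifluoromethanesulfonate, CC(C)(C)[Si](C)(C)OS(=O)(=O)C(F)(F)F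
Why: Lactone hydrolysis (much faster than pivalate hydrolysis) followed by exhaustive silylation traps the C6 hydroxyl before it can relactonise, and the silyl ester is cleaved by mild base far faster than the silyl ethers or the pivalate.

Step 15
Reactants: 22 2-[(1S,2S,3S,4S)-2-(tert-butyldimethylsilyloxy)-7-methyl-4-(pivaloyloxymethyl)-3-(triethylsilyloxy)-1,2,3,4,5,8-hexahydronaphthalen-1-yl]acetic acid
Product: 23 methyl 2-[(1S,2S,3S,4S)-2-(tert-butyldimethylsilyloxy)-7-methyl-4-(pivaloyloxymethyl)-3-(triethylsilyloxy)-1,2,3,4,5,8-hexahydronaphthalen-1-yl]acetate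
Conditions: Me3SiCHN2, MeOH/toluene, 0 °C
Reagents that add atoms: (trimethylsilyl)diazomethane, C[Si](C)(C)C=[N+]=[N-]
Why: Neutral methylation of the acid with the diazoalkane leaves silyl ethers, pivalate and the skipped diene untouched.

Step 16
Reactants: 23 methyl 2-[(1S,2S,3S,4S)-2-(tert-butyldimethylsilyloxy)-7-methyl-4-(pivaloyloxymethyl)-3-(triethylsilyloxy)-1,2,3,4,5,8-hexahydronaphthalen-1-yl]acetate
Product: 25 (1(10)Z)-7β-(methoxycarbonylmethyl)-10-methyl-4β-(pivaloyloxymethyl)-6β-(tert-butyldimethylsilyloxy)-5α-(triethylsilyloxy)cyclodec-1(10)-ene-3,8-dione, via ozonide 24 (not isolated)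
Conditions: O3 (1.0 equiv, Sudan Red 7B end point), CH2Cl2, −78 °C; then Me2S, −78 °C → rt
Reagents that add atoms: ozone, [O-][O+]=O
Why: Ozone adds as a 1,3-dipole to the tetrasubstituted C3=C8 ring-fusion olefin, the primary ozonide undergoes cycloreversion to a ketone and a tethered carbonyl oxide that recombine to ozonide 24, and dimethyl sulfide reduces 24 to the C3 and C8 ketones. The closest known reaction is the ozonolysis of the central olefin of Birch-derived 1,4,5,8-tetrahydronaphthalenes (and of 9,10-octalin) to cyclodecane-1,6-diones. No ring is closed by bond formation: the ten-membered ring is the perimeter of the bicycle and is unveiled when the shared C3–C8 bond is cut. No stereocentre is created; C4 to C7 were set on the rigid six-membered ring and the Z geometry of C1=C10 is inherited from the cyclohexadiene. The step needs chemoselectivity for the tetrasubstituted over the trisubstituted olefin, which rests on the higher nucleophilicity of the tetraalkyl olefin, on one titrated equivalent of ozone at −78 °C, and on the absence of any other electron-rich π-system. The diketone is kept neutral and cold because its α-stereocentres and the 1,6-diketone (transannular aldol) are base-sensitive.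

Step 17
Reactants: 25 (1(10)Z)-7β-(methoxycarbonylmethyl)-10-methyl-4β-(pivaloyloxymethyl)-6β-(tert-butyldimethylsilyloxy)-5α-(triethylsilyloxy)cyclodec-1(10)-ene-3,8-dione
Product: 27 (1(10)Z)-3-hydroxy-4β-(pivaloyloxymethyl)-6β-(tert-butyldimethylsilyloxy)-5α-(triethylsilyloxy)germacr-1(10)-en-12,8α-olide (trans-fused lactone; C3 epimers), via diol ester 26 (not isolated)
Conditions: (S)-Me-CBS oxazaborolidine (0.5 equiv), catecholborane, toluene, −78 → −40 °C; MeOH; then PPTS (cat.), CH2Cl2, rt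
Reagents that add atoms: none
Why: Corey–Bakshi–Shibata reduction under reagent control should deliver hydride to the C8 carbonyl (branched C7 as the large, C9H2 as the small flank) to give the 8α-alcohol trans to the C7 chain without base, the C3 ketone being reduced as well and reoxidised later, and the 8α-hydroxyl then closes the γ-lactone onto the methyl ester.

Step 18
Reactants: 27 (1(10)Z)-3-hydroxy-4β-(pivaloyloxymethyl)-6β-(tert-butyldimethylsilyloxy)-5α-(triethylsilyloxy)germacr-1(10)-en-12,8α-olide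
Product: 30 (1(10)Z)-3-hydroxy-4β-(pivaloyloxymethyl)-6β-(tert-butyldimethylsilyloxy)-5α-(triethylsilyloxy)germacra-1(10),11(13)-dien-12,8α-olide (C3 epimers), via Mannich base 28 (not isolated), via ammonium iodide 29 (not isolated)
Conditions: LiN(iPr)2 (LDA, 2.5 equiv), THF, −78 °C; [Me2N=CH2]I, −78 → 0 °C; then MeI, CH2Cl2/MeOH, rt; then NaHCO3 (aq), rt
Reagents that add atoms: Eschenmoser's salt (N,N-dimethylmethyleneiminium iodide), C=[N+](C)C.[I-]
Why: α-Methylenation by Mannich reaction of the lactone enolate, N-methylation and elimination of trimethylamine is run here because no enolisable ketone is present; the extra base covers the C3 alkoxide and the hindered pivalate should not migrate at low temperature.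

Step 19
Reactants: 30 (1(10)Z)-3-hydroxy-4β-(pivaloyloxymethyl)-6β-(tert-butyldimethylsilyloxy)-5α-(triethylsilyloxy)germacra-1(10),11(13)-dien-12,8α-olide
Product: 32 (1(10)Z)-3-oxo-6β-(tert-butyldimethylsilyloxy)-5α-(triethylsilyloxy)germacra-1(10),4(15),11(13)-trien-12,8α-olide, via pivaloyloxy ketone 31 (not isolated)
Conditions: Dess–Martin periodinane, CH2Cl2, rt; then DBU, 0 °C
Reagents that add atoms: none
Why: Dess–Martin oxidation of the only free hydroxyl regenerates the C3 ketone, and DBU triggers E1cB loss of pivalate from C15 through the C3/C4 enolate, which places the C4=C15 methylene without a regiochemical choice and erases the C4 stereocentre.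

Step 20
Reactants: 32 (1(10)Z)-3-oxo-6β-(tert-butyldimethylsilyloxy)-5α-(triethylsilyloxy)germacra-1(10),4(15),11(13)-trien-12,8α-olide
Product: 33 (1(10)Z)-5α-hydroxy-3-oxo-6β-(tert-butyldimethylsilyloxy)germacra-1(10),4(15),11(13)-trien-12,8α-olide
Conditions: HF·pyridine, pyridine, THF, 0 °C
Reagents that add atoms: none
Why: Selective desilylation, since the allylic triethylsilyl ether is cleaved by buffered fluoride much faster than the tert-butyldimethylsilyl ether.

Step 21
Reactants: 33 (1(10)Z)-5α-hydroxy-3-oxo-6β-(tert-butyldimethylsilyloxy)germacra-1(10),4(15),11(13)-trien-12,8α-olide; 34 angelic acid ((Z)-2-methylbut-2-enoic acid)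
Product: 36 (1(10)Z)-5α-angeloyloxy-3-oxo-6β-(tert-butyldimethylsilyloxy)germacra-1(10),4(15),11(13)-trien-12,8α-olide, via mixed anhydride 35 (not isolated)
Conditions: 34, 2,4,6-Cl3C6H2COCl, Et3N, toluene, rt; then 33, 75 °C
Reagents that add atoms: none
Why: Yamaguchi-type esterification through the mixed trichlorobenzoic anhydride without DMAP should acylate the alcohol at the less hindered angeloyl carbonyl and avoid Z-to-E isomerisation to the tiglate.

Step 22
Reactants: 36 (1(10)Z)-5α-angeloyloxy-3-oxo-6β-(tert-butyldimethylsilyloxy)germacra-1(10),4(15),11(13)-trien-12,8α-olide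
Product: 37 (1(10)Z)-5α-angeloyloxy-6β-hydroxy-3-oxogermacra-1(10),4(15),11(13)-trien-12,8α-olide
Conditions: HF·pyridine, THF, 0 °C → rt
Reagents that add atoms: none
Why: Acidic fluoride desilylation frees the C6 hydroxyl before the acid-sensitive oxirane is present and avoids base-induced acyl migration from O5 to O6.

Step 23
Reactants: 37 (1(10)Z)-5α-angeloyloxy-6β-hydroxy-3-oxogermacra-1(10),4(15),11(13)-trien-12,8α-olide
Product: 38 (1S,10R)-5α-angeloyloxy-1,10-epoxy-6β-hydroxy-3-oxogermacra-4(15),11(13)-dien-12,8α-olide (target)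
Conditions: VO(acac)2 (5 mol %), t-BuOOH, CH2Cl2, 0 °C
Reagents that add atoms: tert-butyl hydroperoxide, CC(C)(C)OO
Why: Hydroxyl-directed epoxidation, in which the vanadate ester of the 6β-hydroxyl should deliver oxygen across the ring to the β-face of the only electron-rich olefin with retention of the cis geometry, setting C1 (S) and C10 (R); the enone, methylene lactone and angelate olefins are electron-poor and inert.

**Compound list**

1 | 6-methyl-1-tetralone | Cc1ccc2c(c1)CCCC2=O | starting material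
2 | 6-methyl-3,4-dihydronaphthalen-1-yl trifluoromethanesulfonate | Cc1ccc2c(c1)CCC=C2OS(=O)(=O)C(F)(F)F | intermediate
3 | (6-methyl-3,4-dihydronaphthalen-1-yl)methanol | Cc1ccc2c(c1)CCC=C2CO | intermediate
4 | [(1S,2S)-1,2-epoxy-6-methyl-1,2,3,4-tetrahydronaphthalen-1-yl]methanol | Cc1ccc2c(c1)CC[C@@H]3O[C@]23CO | intermediate
5 | (1S,2S)-1-(hydroxymethyl)-6-methyl-1,2,3,4-tetrahydronaphthalen-2-ol | Cc1ccc2c(c1)CC[C@H](O)[C@@H]2CO | intermediate
6 | [(1S,2S)-2-hydroxy-6-methyl-1,2,3,4-tetrahydronaphthalen-1-yl]methyl pivalate | Cc1ccc2c(c1)CC[C@H](O)[C@@H]2COC(=O)C(C)(C)C | intermediate (not isolated)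
7 | [(1S,2S)-2-acetoxy-6-methyl-1,2,3,4-tetrahydronaphthalen-1-yl]methyl pivalate | Cc1ccc2c(c1)CC[C@H](OC(C)=O)[C@@H]2COC(=O)C(C)(C)C | intermediate
8 | [(1S,2S)-2-acetoxy-4-bromo-6-methyl-1,2,3,4-tetrahydronaphthalen-1-yl]methyl pivalate (epimers at C–Br) | Cc1ccc2c(c1)C(Br)C[C@H](OC(C)=O)[C@@H]2COC(=O)C(C)(C)C | intermediate
9 | [(1S,2S)-2-acetoxy-6-methyl-1,2-dihydronaphthalen-1-yl]methyl pivalate | Cc1ccc2c(c1)C=C[C@H](OC(C)=O)[C@@H]2COC(=O)C(C)(C)C | intermediate
10 | [(1S,2S)-6-methyl-2-{[1-(trimethylsilyloxy)ethenyl]oxy}-1,2-dihydronaphthalen-1-yl]methyl pivalate | Cc1ccc2c(c1)C=C[C@H](OC(=C)O[Si](C)(C)C)[C@@H]2COC(=O)C(C)(C)C | intermediate (not isolated)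
11 | trimethylsilyl 2-[(1R,4S)-7-methyl-4-(pivaloyloxymethyl)-1,4-dihydronaphthalen-1-yl]acetate | Cc1ccc2c(c1)[C@H](CC(=O)O[Si](C)(C)C)C=C[C@@H]2COC(=O)C(C)(C)C | intermediate (not isolated)
12 | 2-[(1R,4S)-7-methyl-4-(pivaloyloxymethyl)-1,4-dihydronaphthalen-1-yl]acetic acid | Cc1ccc2c(c1)[C@H](CC(=O)O)C=C[C@@H]2COC(=O)C(C)(C)C | intermediate
13 | 2-[(1S,2R,3S,4S)-2,3-epoxy-7-methyl-4-(pivaloyloxymethyl)-1,2,3,4-tetrahydronaphthalen-1-yl]acetic acid | Cc1ccc2c(c1)[C@H](CC(=O)O)[C@H]3O[C@H]3[C@@H]2COC(=O)C(C)(C)C | intermediate (not isolated)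
14 | [(3aS,4S,5S,9bS)-4-hydroxy-8-methyl-2-oxo-1,2,3a,4,5,9b-hexahydronaphtho[2,1-b]furan-5-yl]methyl pivalate | Cc1ccc2c(c1)[C@@H]3CC(=O)O[C@@H]3[C@@H](O)[C@@H]2COC(=O)C(C)(C)C | intermediate
15 | lithium 2-[(1S,2S,3S,4S)-2,3-dihydroxy-4-(hydroxymethyl)-7-methyl-1,2,3,4-tetrahydronaphthalen-1-yl]acetate | Cc1ccc2c(c1)[C@H](CC(=O)[O-])[C@H](O)[C@@H](O)[C@@H]2CO.[Li+] | intermediate
16 | 2-[(1S,2S,3S,4S)-2,3-dihydroxy-4-(hydroxymethyl)-7-methyl-1,2,3,4,5,8-hexahydronaphthalen-1-yl]acetic acid | OC[C@H]1[C@H](O)[C@@H](O)[C@@H](CC(=O)O)C2=C1CC=C(C)C2 | intermediate (not isolated)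
17 | (3aS,4S,5S,9bS)-4-hydroxy-5-(hydroxymethyl)-8-methyl-3a,4,5,6,9,9b-hexahydronaphtho[2,1-b]furan-2(1H)-one | OC[C@H]1[C@H](O)[C@H]3OC(=O)C[C@H]3C2=C1CC=C(C)C2 | intermediate
18 | [(3aS,4S,5S,9bS)-4-hydroxy-8-methyl-2-oxo-1,2,3a,4,5,6,9,9b-octahydronaphtho[2,1-b]furan-5-yl]methyl pivalate | CC(C)(C)C(=O)OC[C@H]1[C@H](O)[C@H]3OC(=O)C[C@H]3C2=C1CC=C(C)C2 | intermediate
19 | [(3aS,4S,5S,9bS)-8-methyl-2-oxo-4-(triethylsilyloxy)-1,2,3a,4,5,6,9,9b-octahydronaphtho[2,1-b]furan-5-yl]methyl pivalate | CC(C)(C)C(=O)OC[C@H]1[C@H](O[Si](CC)(CC)CC)[C@H]3OC(=O)C[C@H]3C2=C1CC=C(C)C2 | intermediate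
20 | lithium 2-[(1S,2S,3S,4S)-2-hydroxy-7-methyl-4-(pivaloyloxymethyl)-3-(triethylsilyloxy)-1,2,3,4,5,8-hexahydronaphthalen-1-yl]acetate | CC(C)(C)C(=O)OC[C@H]1[C@H](O[Si](CC)(CC)CC)[C@@H](O)[C@@H](CC(=O)[O-])C2=C1CC=C(C)C2.[Li+] | intermediate (not isolated)
21 | tert-butyldimethylsilyl 2-[(1S,2S,3S,4S)-2-(tert-butyldimethylsilyloxy)-7-methyl-4-(pivaloyloxymethyl)-3-(triethylsilyloxy)-1,2,3,4,5,8-hexahydronaphthalen-1-yl]acetate | CC(C)(C)C(=O)OC[C@H]1[C@H](O[Si](CC)(CC)CC)[C@@H](O[Si](C)(C)C(C)(C)C)[C@@H](CC(=O)O[Si](C)(C)C(C)(C)C)C2=C1CC=C(C)C2 | intermediate (not isolated)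
22 | 2-[(1S,2S,3S,4S)-2-(tert-butyldimethylsilyloxy)-7-methyl-4-(pivaloyloxymethyl)-3-(triethylsilyloxy)-1,2,3,4,5,8-hexahydronaphthalen-1-yl]acetic acid | CC(C)(C)C(=O)OC[C@H]1[C@H](O[Si](CC)(CC)CC)[C@@H](O[Si](C)(C)C(C)(C)C)[C@@H](CC(=O)O)C2=C1CC=C(C)C2 | intermediate
23 | methyl 2-[(1S,2S,3S,4S)-2-(tert-butyldimethylsilyloxy)-7-methyl-4-(pivaloyloxymethyl)-3-(triethylsilyloxy)-1,2,3,4,5,8-hexahydronaphthalen-1-yl]acetate (key-step precursor) | CC(C)(C)C(=O)OC[C@H]1[C@H](O[Si](CC)(CC)CC)[C@@H](O[Si](C)(C)C(C)(C)C)[C@@H](CC(=O)OC)C2=C1CC=C(C)C2 | intermediate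
24 | secondary ozonide (1,2,4-trioxolane bridging C3 and C8) of 23 | CC(C)(C)C(=O)OC[C@H]1[C@H](O[Si](CC)(CC)CC)[C@@H](O[Si](C)(C)C(C)(C)C)[C@@H](CC(=O)OC)C23OOC1(O2)CC=C(C)C3 | intermediate (not isolated)
25 | (1(10)Z)-7β-(methoxycarbonylmethyl)-10-methyl-4β-(pivaloyloxymethyl)-6β-(tert-butyldimethylsilyloxy)-5α-(triethylsilyloxy)cyclodec-1(10)-ene-3,8-dione (key-step product) | CC(C)(C)C(=O)OC[C@H]1[C@H](O[Si](CC)(CC)CC)[C@@H](O[Si](C)(C)C(C)(C)C)[C@@H](CC(=O)OC)C(=O)C/C(C)=C\CC1=O | intermediate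
26 | 3,8α-diol methyl ester from reduction of 25 (C3 epimers) | CC(C)(C)C(=O)OC[C@H]1[C@H](O[Si](CC)(CC)CC)[C@@H](O[Si](C)(C)C(C)(C)C)[C@@H](CC(=O)OC)[C@H](O)C/C(C)=C\CC1O | intermediate (not isolated)
27 | (1(10)Z)-3-hydroxy-4β-(pivaloyloxymethyl)-6β-(tert-butyldimethylsilyloxy)-5α-(triethylsilyloxy)germacr-1(10)-en-12,8α-olide (C3 epimers) | CC(C)(C)C(=O)OC[C@H]1[C@H](O[Si](CC)(CC)CC)[C@@H](O[Si](C)(C)C(C)(C)C)[C@H]2CC(=O)O[C@@H]2C/C(C)=C\CC1O | intermediate
28 | 13-(dimethylamino) Mannich base of 27 (C11 epimers) | CC(C)(C)C(=O)OC[C@H]1[C@H](O[Si](CC)(CC)CC)[C@@H](O[Si](C)(C)C(C)(C)C)[C@H]2C(CN(C)C)C(=O)O[C@@H]2C/C(C)=C\CC1O | intermediate (not isolated)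
29 | 13-(trimethylammonio) iodide of 28 | CC(C)(C)C(=O)OC[C@H]1[C@H](O[Si](CC)(CC)CC)[C@@H](O[Si](C)(C)C(C)(C)C)[C@H]2C(C[N+](C)(C)C)C(=O)O[C@@H]2C/C(C)=C\CC1O.[I-] | intermediate (not isolated)
30 | (1(10)Z)-3-hydroxy-4β-(pivaloyloxymethyl)-6β-(tert-butyldimethylsilyloxy)-5α-(triethylsilyloxy)germacra-1(10),11(13)-dien-12,8α-olide (C3 epimers) | CC(C)(C)C(=O)OC[C@H]1[C@H](O[Si](CC)(CC)CC)[C@@H](O[Si](C)(C)C(C)(C)C)[C@H]2C(=C)C(=O)O[C@@H]2C/C(C)=C\CC1O | intermediate
31 | (1(10)Z)-3-oxo-4β-(pivaloyloxymethyl)-6β-(tert-butyldimethylsilyloxy)-5α-(triethylsilyloxy)germacra-1(10),11(13)-dien-12,8α-olide | CC(C)(C)C(=O)OC[C@H]1[C@H](O[Si](CC)(CC)CC)[C@@H](O[Si](C)(C)C(C)(C)C)[C@H]2C(=C)C(=O)O[C@@H]2C/C(C)=C\CC1=O | intermediate (not isolated)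
32 | (1(10)Z)-3-oxo-6β-(tert-butyldimethylsilyloxy)-5α-(triethylsilyloxy)germacra-1(10),4(15),11(13)-trien-12,8α-olide | C=C1[C@H](O[Si](CC)(CC)CC)[C@@H](O[Si](C)(C)C(C)(C)C)[C@H]2C(=C)C(=O)O[C@@H]2C/C(C)=C\CC1=O | intermediate
33 | (1(10)Z)-5α-hydroxy-3-oxo-6β-(tert-butyldimethylsilyloxy)germacra-1(10),4(15),11(13)-trien-12,8α-olide | C=C1[C@H](O)[C@@H](O[Si](C)(C)C(C)(C)C)[C@H]2C(=C)C(=O)O[C@@H]2C/C(C)=C\CC1=O | intermediate
34 | angelic acid ((Z)-2-methylbut-2-enoic acid) | C/C=C(/C)C(=O)O | starting material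
35 | angelic 2,4,6-trichlorobenzoic anhydride | C/C=C(/C)C(=O)OC(=O)c1c(Cl)cc(Cl)cc1Cl | intermediate (not isolated)
36 | (1(10)Z)-5α-angeloyloxy-3-oxo-6β-(tert-butyldimethylsilyloxy)germacra-1(10),4(15),11(13)-trien-12,8α-olide | C=C1[C@H](OC(=O)/C(C)=C\C)[C@@H](O[Si](C)(C)C(C)(C)C)[C@H]2C(=C)C(=O)O[C@@H]2C/C(C)=C\CC1=O | intermediate
37 | (1(10)Z)-5α-angeloyloxy-6β-hydroxy-3-oxogermacra-1(10),4(15),11(13)-trien-12,8α-olide | C=C1[C@H](OC(=O)/C(C)=C\C)[C@@H](O)[C@H]2C(=C)C(=O)O[C@@H]2C/C(C)=C\CC1=O | intermediate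
38 | (1S,10R)-5α-angeloyloxy-1,10-epoxy-6β-hydroxy-3-oxogermacra-4(15),11(13)-dien-12,8α-olide (CNP0348992.1) | C=C1C(=O)O[C@@H]2C[C@@]3(C)O[C@H]3CC(=O)C(=C)[C@H](OC(=O)/C(C)=C\C)[C@@H](O)[C@@H]12 | target

**Totals and risks**

Total step count: 23. Longest linear sequence: 23 steps (1 → 38); angelic acid 34 enters in step 21.

The three steps most likely to fail:

Step 16 (ozonolysis). Ozone is a rather unselective electrophile, so the two alkyl-substituted olefins may not be discriminated well enough: attack at C1=C10 or over-oxidation would erode the diketone. The fallback sets out from 23. Peracid epoxidation, which responds far more strongly to olefin substitution (mCPBA, NaHCO3, CH2Cl2, −20 °C), should give the ring-fusion epoxide F1. Periodic acid (H5IO6, THF/H2O, 0 °C) then opens it to the ditertiary glycol and cleaves it, and the route is rejoined at 25.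

Step 17 (C8 reduction). Hydride may be delivered under substrate control (Felkin–Anh attack anti to the C6 branch) instead of catalyst control, which gives the 8β-alkoxide and a cis-fused lactone. The fallback sets out from 25 and accepts this bias. NaBH4/CeCl3·7H2O (MeOH, −40 °C) followed by PPTS should give the 8-epi lactone F2. LiOH (THF/H2O, 0 °C, careful acidification to pH 4, used at once) gives the 8β-hydroxy acid F3. Mitsunobu lactonisation (PPh3, diisopropyl azodicarboxylate, THF, 0 °C) closes the γ-lactone with inversion at C8, and the route is rejoined at 27.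

Step 23 (epoxidation). Facial selectivity may be poor: the vanadate of the 6β-hydroxyl may not reach across the flexible ten-membered ring, and undirected attack on the exposed olefin face would give the 1,10-epimeric oxirane. The fallback sets out from 36, with C6 still silylated. NBS in aqueous THF should place bromine on the exposed face at C1 and water anti at C10, giving bromohydrin F4. Ag2O closes the oxirane by rear-side displacement, so that oxygen ends on the face opposite to the first attack (silyl ether F5). Bu4NF/AcOH removes the silyl group, and the route is rejoined at 38.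

**Further compounds**

F1 | step 16 | C3,C8 ring-fusion epoxide of 23 | CC(C)(C)C(=O)OC[C@H]1[C@H](O[Si](CC)(CC)CC)[C@@H](O[Si](C)(C)C(C)(C)C)[C@@H](CC(=O)OC)C23OC12CC=C(C)C3
F2 | step 17 | 8-epi lactone of 27 (12,8β-olide, cis-fused; C3 epimers) | CC(C)(C)C(=O)OC[C@H]1[C@H](O[Si](CC)(CC)CC)[C@@H](O[Si](C)(C)C(C)(C)C)[C@H]2CC(=O)O[C@H]2C/C(C)=C\CC1O
F3 | step 17 | 3,8β-dihydroxy acid from F2 (C3 epimers) | CC(C)(C)C(=O)OC[C@H]1[C@H](O[Si](CC)(CC)CC)[C@@H](O[Si](C)(C)C(C)(C)C)[C@@H](CC(=O)O)[C@@H](O)C/C(C)=C\CC1O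
F4 | step 23 | 1α-bromo-10β-hydroxy bromohydrin of 36 | C=C1[C@H](OC(=O)/C(C)=C\C)[C@@H](O[Si](C)(C)C(C)(C)C)[C@H]2C(=C)C(=O)O[C@@H]2C[C@@](C)(O)[C@H](Br)CC1=O
F5 | step 23 | 6-O-tert-butyldimethylsilyl ether of 38 | C=C1[C@H](OC(=O)/C(C)=C\C)[C@@H](O[Si](C)(C)C(C)(C)C)[C@H]2C(=C)C(=O)O[C@@H]2C[C@@]3(C)O[C@H]3CC1=O
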